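**Assumption:** IUPAC quinic acid numbering is used (C-1 carries CO2H; 3-OH cis to 4-OH; 5-OH trans to 4-OH and cis to CO2H). Read this way, the target is 1,3,5-tri-O-(E)-caffeoyl-4-O-succinylquinic acid with the configuration of natural (−)-quinic acid (7).

## Retrosynthetic overview

1. Target 20 ⇐ global Pd(0) deallylation of the octa-allyl compound 19 (six aryl allyl ethers, two allyl esters).
2. 19 ⇐ 3,5-di-O-acylation of diol 18 with acid chloride 6; 18 ⇐ 4-O-succinylation of the 3,5-bis-TBS ether 13 with mono-allyl succinate 16, then desilylation.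
3. 13 ⇐ (−)-quinic acid 7: acetonide-lactone 8 exposes only the tertiary 1-OH for the first caffeoylation; then acid hydrolysis, allyl ester, and 3,5-selective silylation that leaves the 4-OH free.
4. Caffeoyl unit 6 ⇐ key C–C bond: Knoevenagel–Doebner (aldol-type) condensation of 3,4-bis(allyloxy)benzaldehyde 2 with malonic acid 3.
5. Rings: no ring is built. The cyclohexane comes intact from 7 and the arenes from 1; the lactone and acetonide rings of 8 are temporary and are opened in step 6.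

## Route

Step 1
Reactants: 1 3,4-dihydroxybenzaldehyde
Product: 2 3,4-bis(allyloxy)benzaldehyde
Conditions: allyl bromide (2.5 equiv), K2CO3, DMF, 60 °C, N2
Reagents that add atoms: allyl bromide, C=CCBr
Why: Williamson ether synthesis; both phenoxides undergo SN2 alkylation and the aldehyde is inert.

Step 2
Reactants: 2 3,4-bis(allyloxy)benzaldehyde; 3 malonic acid
Product: 5 (E)-3-[3,4-bis(allyloxy)phenyl]prop-2-enoic acid, via arylidenemalonic acid 4 (not isolated)
Conditions: malonic acid (2 equiv), pyridine, piperidine (cat.), 90 °C then reflux; HCl work-up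
Reagents that add atoms: none
Why: Knoevenagel–Doebner condensation (aldol-type addition of malonic acid to the aldehyde, dehydration, decarboxylation) forms the key C–C bond and gives the thermodynamic E-alkene.

Step 3
Reactants: 5 (E)-3-[3,4-bis(allyloxy)phenyl]prop-2-enoic acid
Product: 6 (E)-3-[3,4-bis(allyloxy)phenyl]prop-2-enoyl chloride
Conditions: (COCl)2 (1.5 equiv), DMF (cat.), CH2Cl2, 0 °C to rt; evaporate, use crude
Reagents that add atoms: oxalyl chloride, ClC(=O)C(=O)Cl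
Why: Acid chloride formation through the Vilsmeier-type chloroiminium catalyst; allyl ethers and the E-alkene are untouched.

Step 4
Reactants: 7 (−)-quinic acid
Product: 8 3,4-O-isopropylidene-1,5-quinide (quinic acid 1,5-lactone 3,4-acetonide, free tertiary 1-OH)
Conditions: 2,2-dimethoxypropane (3 equiv), TsOH·H2O (cat.), acetone, reflux
Reagents that add atoms: 2,2-dimethoxypropane, COC(C)(C)OC
Why: Acid-catalysed acetalisation of the cis-3,4-diol and lactonisation of CO2H onto the cis 5-OH; no stereocentre is touched and only the 1-OH stays free.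

Step 5
Reactants: 8 3,4-O-isopropylidene-1,5-quinide; 6 (E)-3-[3,4-bis(allyloxy)phenyl]prop-2-enoyl chloride
Product: 9 1-O-[(E)-3,4-bis(allyloxy)cinnamoyl]-3,4-O-isopropylidene-1,5-quinide
Conditions: 6 (1.4 equiv), DMAP (0.5 equiv), pyridine/CH2Cl2, 0 °C to rt, 16 h
Reagents that add atoms: none
Why: DMAP-catalysed acylation of the only free hydroxyl; in the bicyclic lactone the tertiary 1-OH is equatorial and accessible.

Step 6
Reactants: 9 1-O-[(E)-3,4-bis(allyloxy)cinnamoyl]-3,4-O-isopropylidene-1,5-quinide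
Product: 11 1-O-[(E)-3,4-bis(allyloxy)cinnamoyl]quinic acid, via lactone diol 10 (not isolated)
Conditions: 1 M aq. HCl/THF (1:3), rt, 5–8 d (HPLC control)
Reagents that add atoms: water, O
Why: Acid-catalysed acetal hydrolysis followed by acyl–oxygen (AAC2) hydrolysis of the strained γ-lactone; the hindered tertiary cinnamate and the aryl allyl ethers survive dilute acid, and no C–O bond at a stereocentre is broken.

Step 7
Reactants: 11 1-O-[(E)-3,4-bis(allyloxy)cinnamoyl]quinic acid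
Product: 12 allyl 1-O-[(E)-3,4-bis(allyloxy)cinnamoyl]quinate
Conditions: allyl bromide (1.5 equiv), KHCO3 (1.5 equiv), DMF, rt, 16 h
Reagents that add atoms: allyl bromide, C=CCBr
Why: SN2 O-alkylation of the carboxylate; bicarbonate deprotonates only the acid, so the three alcohols are not alkylated and the 1-ester does not migrate.

Step 8
Reactants: 12 allyl 1-O-[(E)-3,4-bis(allyloxy)cinnamoyl]quinate
Product: 13 allyl 1-O-[(E)-3,4-bis(allyloxy)cinnamoyl]-3,5-bis-O-(tert-butyldimethylsilyl)quinate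
Conditions: TBSCl (2.3 equiv), imidazole (5 equiv), DMF, 0 °C to rt
Reagents that add atoms: tert-butyldimethylsilyl chloride, CC(C)(C)[Si](C)(C)Cl
Why: Regioselective silylation; the 3- and 5-OH each have a CH2 neighbour, while the 4-OH is flanked on both sides and stays free, the selectivity known for quinate esters.

Step 9
Reactants: 14 succinic anhydride; 15 allyl alcohol
Product: 16 4-(allyloxy)-4-oxobutanoic acid (mono-allyl succinate)
Conditions: allyl alcohol (1.2 equiv), DMAP (5 mol %), toluene, 90 °C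
Reagents that add atoms: none
Why: Alcoholysis of a cyclic anhydride stops cleanly at the mono-ester.

Step 10
Reactants: 13 allyl 1-O-[(E)-3,4-bis(allyloxy)cinnamoyl]-3,5-bis-O-(tert-butyldimethylsilyl)quinate; 16 4-(allyloxy)-4-oxobutanoic acid
Product: 17 allyl 4-O-[4-(allyloxy)-4-oxobutanoyl]-1-O-[(E)-3,4-bis(allyloxy)cinnamoyl]-3,5-bis-O-(tert-butyldimethylsilyl)quinate
Conditions: 16 (3 equiv), EDC·HCl (3 equiv), DMAP (1 equiv), CH2Cl2, rt to 35 °C, 24 h
Reagents that add atoms: none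
Why: Steglich esterification of the only free hydroxyl (4-OH), which fixes the succinyl group at O-4 unambiguously.

Step 11
Reactants: 17 allyl 4-O-[4-(allyloxy)-4-oxobutanoyl]-1-O-[(E)-3,4-bis(allyloxy)cinnamoyl]-3,5-bis-O-(tert-butyldimethylsilyl)quinate
Product: 18 allyl 4-O-[4-(allyloxy)-4-oxobutanoyl]-1-O-[(E)-3,4-bis(allyloxy)cinnamoyl]quinate (3,5-diol)
Conditions: HF·pyridine, pyridine/THF, 0 °C to rt
Reagents that add atoms: none
Why: Fluoride-mediated desilylation in a weakly acidic buffer, where 4→3/4→5 acyl migration is slow and all esters and allyl groups are stable.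

Step 12
Reactants: 18 allyl 4-O-[4-(allyloxy)-4-oxobutanoyl]-1-O-[(E)-3,4-bis(allyloxy)cinnamoyl]quinate; 6 (E)-3-[3,4-bis(allyloxy)phenyl]prop-2-enoyl chloride
Product: 19 allyl 4-O-[4-(allyloxy)-4-oxobutanoyl]-1,3,5-tris-O-[(E)-3,4-bis(allyloxy)cinnamoyl]quinate
Conditions: 6 (3 equiv), pyridine, DMAP (0.2 equiv), CH2Cl2, 0 °C to rt
Reagents that add atoms: none
Why: DMAP-catalysed acylation of the two secondary hydroxyls with the acid chloride is fast enough at 0 °C to outrun succinyl migration; O-acylation retains configuration.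

Step 13
Reactants: 19 allyl 4-O-[4-(allyloxy)-4-oxobutanoyl]-1,3,5-tris-O-[(E)-3,4-bis(allyloxy)cinnamoyl]quinate
Product: 20 1,3,5-tri-O-[(E)-caffeoyl]-4-O-succinylquinic acid (CNP0143991.1)
Conditions: Pd(PPh3)4 (10 mol %), morpholine (16 equiv), degassed THF, rt, 2–3 h; cold dilute HCl work-up, RP-18 chromatography
Reagents that add atoms: none
Why: Tsuji–Trost deallylation; Pd(0) ionises all allyl esters and aryl allyl ethers to π-allyl complexes that morpholine traps, leaving the four acyl esters, the E-alkenes and all stereocentres untouched.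

## Compound list

1 | 3,4-dihydroxybenzaldehyde | O=Cc1ccc(O)c(O)c1 | starting material
2 | 3,4-bis(allyloxy)benzaldehyde | O=Cc1ccc(OCC=C)c(OCC=C)c1 | intermediate
3 | malonic acid | OC(=O)CC(=O)O | starting material
4 | 2-[3,4-bis(allyloxy)benzylidene]malonic acid (not isolated) | OC(=O)C(=Cc1ccc(OCC=C)c(OCC=C)c1)C(=O)O | intermediate
5 | (E)-3-[3,4-bis(allyloxy)phenyl]prop-2-enoic acid | OC(=O)/C=C/c1ccc(OCC=C)c(OCC=C)c1 | intermediate
6 | (E)-3-[3,4-bis(allyloxy)phenyl]prop-2-enoyl chloride | ClC(=O)/C=C/c1ccc(OCC=C)c(OCC=C)c1 | intermediate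
7 | (−)-quinic acid, (1S,3R,4S,5R)-1,3,4,5-tetrahydroxycyclohexane-1-carboxylic acid | O[C@H]1[C@H](O)C[C@](O)(C(=O)O)C[C@H]1O | starting material
8 | 3,4-O-isopropylidene-1,5-quinide | CC1(C)O[C@H]2[C@H](O3)C[C@](O)(C3=O)C[C@H]2O1 | intermediate
9 | 1-O-[(E)-3,4-bis(allyloxy)cinnamoyl]-3,4-O-isopropylidene-1,5-quinide | CC1(C)O[C@H]2[C@H](O3)C[C@](OC(=O)/C=C/c4ccc(OCC=C)c(OCC=C)c4)(C3=O)C[C@H]2O1 | intermediate
10 | 1-O-[(E)-3,4-bis(allyloxy)cinnamoyl]-1,5-quinide, 3,4-diol (not isolated) | O[C@H]1[C@H](O2)C[C@](OC(=O)/C=C/c3ccc(OCC=C)c(OCC=C)c3)(C2=O)C[C@H]1O | intermediate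
11 | 1-O-[(E)-3,4-bis(allyloxy)cinnamoyl]quinic acid | O[C@H]1[C@H](O)C[C@](OC(=O)/C=C/c2ccc(OCC=C)c(OCC=C)c2)(C(=O)O)C[C@H]1O | intermediate
12 | allyl 1-O-[(E)-3,4-bis(allyloxy)cinnamoyl]quinate | O[C@H]1[C@H](O)C[C@](OC(=O)/C=C/c2ccc(OCC=C)c(OCC=C)c2)(C(=O)OCC=C)C[C@H]1O | intermediate
13 | allyl 1-O-[(E)-3,4-bis(allyloxy)cinnamoyl]-3,5-bis-O-(tert-butyldimethylsilyl)quinate | O[C@H]1[C@H](O[Si](C)(C)C(C)(C)C)C[C@](OC(=O)/C=C/c2ccc(OCC=C)c(OCC=C)c2)(C(=O)OCC=C)C[C@H]1O[Si](C)(C)C(C)(C)C | intermediate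
14 | succinic anhydride | O=C1CCC(=O)O1 | starting material
15 | allyl alcohol | OCC=C | starting material
16 | 4-(allyloxy)-4-oxobutanoic acid | OC(=O)CCC(=O)OCC=C | intermediate
17 | allyl 4-O-[4-(allyloxy)-4-oxobutanoyl]-1-O-[(E)-3,4-bis(allyloxy)cinnamoyl]-3,5-bis-O-(tert-butyldimethylsilyl)quinate | C=CCOC(=O)CCC(=O)O[C@H]1[C@H](O[Si](C)(C)C(C)(C)C)C[C@](OC(=O)/C=C/c2ccc(OCC=C)c(OCC=C)c2)(C(=O)OCC=C)C[C@H]1O[Si](C)(C)C(C)(C)C | intermediate
18 | allyl 4-O-[4-(allyloxy)-4-oxobutanoyl]-1-O-[(E)-3,4-bis(allyloxy)cinnamoyl]quinate | C=CCOC(=O)CCC(=O)O[C@H]1[C@H](O)C[C@](OC(=O)/C=C/c2ccc(OCC=C)c(OCC=C)c2)(C(=O)OCC=C)C[C@H]1O | intermediate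
19 | allyl 4-O-[4-(allyloxy)-4-oxobutanoyl]-1,3,5-tris-O-[(E)-3,4-bis(allyloxy)cinnamoyl]quinate | C=CCOC(=O)CCC(=O)O[C@H]1[C@H](OC(=O)/C=C/c2ccc(OCC=C)c(OCC=C)c2)C[C@](OC(=O)/C=C/c2ccc(OCC=C)c(OCC=C)c2)(C(=O)OCC=C)C[C@H]1OC(=O)/C=C/c1ccc(OCC=C)c(OCC=C)c1 | intermediate
20 | 1,3,5-tri-O-[(E)-caffeoyl]-4-O-succinylquinic acid | O=C(O)CCC(=O)O[C@H]1[C@H](OC(=O)/C=C/c2ccc(O)c(O)c2)C[C@](OC(=O)/C=C/c2ccc(O)c(O)c2)(C(=O)O)C[C@H]1OC(=O)/C=C/c1ccc(O)c(O)c1 | target

## Totals

Total step count: 13.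
Longest linear sequence: 11 steps (1, 2, 3, 5, 6, 7, 8, 10, 11, 12, 13).

## Three steps most likely to fail, with fallbacks

**Step 6 (slow acid hydrolysis of lactone and acetonide with the 1-O-ester in place).** The risks are incomplete lactone opening or partial loss of the 1-O-cinnamoyl group. The fallback sets out from 7 and comes back at 17, leaving the quinide detour altogether. The caesium salt of 7 is alkylated with allyl bromide (Cs2CO3 0.5 equiv, DMF, rt) to give allyl quinate F1. This is silylated with TBSCl/imidazole in DMF to allyl 3,5-bis-O-(tert-butyldimethylsilyl)quinate F2. The secondary 4-OH is then esterified with 16 (EDC·HCl, DMAP, CH2Cl2) to give allyl 4-O-[4-(allyloxy)-4-oxobutanoyl]-3,5-bis-O-(tert-butyldimethylsilyl)quinate F3. Finally the remaining tertiary 1-OH is acylated under forcing conditions with 6 (DMAP 1 equiv, pyridine, 1,2-dichloroethane, 60 °C) to give 17.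

**Step 10 (esterification of the 4-OH flanked by two OTBS groups).** The risk is that carbodiimide activation is too slow and N-acylurea formation wins. The fallback sets out from 13 and comes back at 17. Succinic anhydride 14 is opened by the 4-OH of 13 (DMAP 1 equiv, Et3N, toluene, 70 °C) to give the 4-O-hemisuccinate F4. Its carboxylate is then alkylated with allyl bromide (KHCO3, DMF, rt) to give 17.

**Step 12 (double acylation next to the 4-O-succinyl ester).** The axial 3-OH is hindered, and base-promoted succinyl migration could compete. The fallback sets out from 18 and comes back at 19, avoiding basic acylation by building the two cinnamates on the ring. Diol 18 is heated with Meldrum's acid (2,2-dimethyl-1,3-dioxane-4,6-dione) in toluene at 90 °C without base to give the 3,5-bis(hydrogen malonate) F5. This undergoes Knoevenagel–Doebner condensation with aldehyde 2 (2.5 equiv, DMAP, cat. piperidine, DMF, rt to 40 °C). The condensation passes through the bis(arylidenemalonate half-ester) F6 (not isolated), which decarboxylates to the E,E-diester 19.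

## Further compounds

F1 | step 6 | allyl quinate | O[C@H]1[C@H](O)C[C@](O)(C(=O)OCC=C)C[C@H]1O
F2 | step 6 | allyl 3,5-bis-O-(tert-butyldimethylsilyl)quinate | O[C@H]1[C@H](O[Si](C)(C)C(C)(C)C)C[C@](O)(C(=O)OCC=C)C[C@H]1O[Si](C)(C)C(C)(C)C
F3 | step 6 | allyl 4-O-[4-(allyloxy)-4-oxobutanoyl]-3,5-bis-O-(tert-butyldimethylsilyl)quinate | C=CCOC(=O)CCC(=O)O[C@H]1[C@H](O[Si](C)(C)C(C)(C)C)C[C@](O)(C(=O)OCC=C)C[C@H]1O[Si](C)(C)C(C)(C)C
F4 | step 10 | allyl 4-O-(3-carboxypropanoyl)-1-O-[(E)-3,4-bis(allyloxy)cinnamoyl]-3,5-bis-O-(tert-butyldimethylsilyl)quinate | OC(=O)CCC(=O)O[C@H]1[C@H](O[Si](C)(C)C(C)(C)C)C[C@](OC(=O)/C=C/c2ccc(OCC=C)c(OCC=C)c2)(C(=O)OCC=C)C[C@H]1O[Si](C)(C)C(C)(C)C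
F5 | step 12 | allyl 4-O-[4-(allyloxy)-4-oxobutanoyl]-1-O-[(E)-3,4-bis(allyloxy)cinnamoyl]-3,5-bis-O-(carboxyacetyl)quinate | C=CCOC(=O)CCC(=O)O[C@H]1[C@H](OC(=O)CC(=O)O)C[C@](OC(=O)/C=C/c2ccc(OCC=C)c(OCC=C)c2)(C(=O)OCC=C)C[C@H]1OC(=O)CC(=O)O
F6 | step 12 | allyl 4-O-[4-(allyloxy)-4-oxobutanoyl]-1-O-[(E)-3,4-bis(allyloxy)cinnamoyl]-3,5-bis-O-{2-carboxy-3-[3,4-bis(allyloxy)phenyl]prop-2-enoyl}quinate (not isolated) | C=CCOC(=O)CCC(=O)O[C@H]1[C@H](OC(=O)C(=Cc2ccc(OCC=C)c(OCC=C)c2)C(=O)O)C[C@](OC(=O)/C=C/c2ccc(OCC=C)c(OCC=C)c2)(C(=O)OCC=C)C[C@H]1OC(=O)C(=Cc1ccc(OCC=C)c(OCC=C)c1)C(=O)O
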